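**Strategy.** The dihydrofuran is disconnected at two bonds, CH2–C(quaternary) and O–CH, which leads back to aromatic, Cs-symmetric deoxycohumulone and an enantiopure epoxy-prenyl iodide. The key step is a desymmetrising dearomative [3+2] annulation under a chiral ammonium phase-transfer catalyst: one of the two prenyl-bearing ring carbons is C-alkylated, and the neighbouring enol oxygen then opens the epoxide 5-exo. It exploits the C,O-1,3-dinucleophile of the carbocycle (benzofuran numbering: quaternary C3a and the oxygen on C7a) and the C3–C2 unit of the furan ring as a 1,2-dielectrophile. One operation forms two bonds, the five-membered ring and both stereocentres.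

Key step: step 5

Assumption: the sense of induction of the cinchona ammonium salt in step 5 cannot be derived from first principles; the cinchonidinium catalyst is written, and its cinchoninium pseudoenantiomer is the direct substitute if that proves to be the matched partner of iodide 9.

Step 1
Reactants: 1 phloroglucinol; 2 isobutyryl chloride
Product: 3 2-methyl-1-(2,4,6-trihydroxyphenyl)propan-1-one (phlorisobutyrophenone)
Conditions: AlCl3 (3 equiv), PhNO2, 23 → 65 °C; then aq. HCl
Reagents that add atoms: none
Why: Friedel–Crafts C-acylation of the strongly activated triol should stop at the mono-ketone, because the AlCl3-complexed aryl ketone is deactivated towards a second acylation.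

Step 2
Reactants: 3 phlorisobutyrophenone; 4 prenyl bromide (2 equiv)
Product: 5 deoxycohumulone, 2-methyl-1-[2,4,6-trihydroxy-3,5-bis(3-methylbut-2-en-1-yl)phenyl]propan-1-one
Conditions: 10% aq. KOH, 0 °C
Reagents that add atoms: none
Why: Phenolate C-alkylation (SN2) in water, where hydrogen bonding to oxygen favours C- over O-prenylation, should fill the two equivalent free ring positions; limiting the bromide to two equivalents holds back the third, dearomatising prenylation.

Step 3
Reactants: 6 prenol (3-methylbut-2-en-1-ol)
Product: 8 (R)-(3,3-dimethyloxiran-2-yl)methyl 4-methylbenzenesulfonate, via (R)-3,3-dimethylglycidol 7 (not isolated)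
Conditions: Ti(OiPr)4 (5 mol %), D-(−)-DIPT (7 mol %), cumene hydroperoxide, 4 Å MS, CH2Cl2, −20 °C; then P(OMe)3; then TsCl, Et3N, DMAP (cat.), −10 °C
Reagents that add atoms: cumene hydroperoxide CC(C)(OO)c1ccccc1; tosyl chloride Cc1ccc(cc1)S(Cl)(=O)=O
Why: Sharpless asymmetric epoxidation sets the epoxide carbon as (R) with the D-(−)-tartrate (L-(+)-tartrates give the 2S series with 3-substituted primary allylic alcohols), and in situ tosylation traps the volatile, water-soluble epoxy alcohol without touching the stereocentre.

Step 4
Reactants: 8 (R)-(3,3-dimethyloxiran-2-yl)methyl 4-methylbenzenesulfonate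
Product: 9 (S)-2-(iodomethyl)-3,3-dimethyloxirane
Conditions: NaI (2 equiv), NaHCO3 (cat.), acetone, 23 °C, dark
Reagents that add atoms: sodium iodide [Na+].[I-]
Why: Finkelstein SN2 exchange at the primary carbon, accelerated by the adjacent epoxide, leaves the stereocentre untouched; the descriptor changes from R to S only because CH2I outranks the ring carbon.

Step 5
Reactants: 5 deoxycohumulone; 9 (S)-2-(iodomethyl)-3,3-dimethyloxirane (1.2 equiv)
Product: 11 (2S,3aS)-6-hydroxy-2-(2-hydroxypropan-2-yl)-3a,7-bis(3-methylbut-2-en-1-yl)-5-(2-methylpropanoyl)-3,3a-dihydro-1-benzofuran-4(2H)-one (target), via C-alkylated epoxy enolate 10 (not isolated)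
Conditions: O-allyl-N-(9-anthracenylmethyl)cinchonidinium bromide (20 mol %), CsOH·H2O (2.5 equiv), toluene, −40 → 23 °C; then aq. citric acid
Reagents that add atoms: none
Why: The phenolate of Cs-symmetric 5, paired with the chiral ammonium ion, is C-alkylated (SN2) by the α-epoxy iodide 9 at one of its two prenylated carbons (C3/C5 of the aryl ketone), which dearomatises the ring and creates the quaternary carbon of 10; the enolate oxygen between this carbon and the remaining prenylated carbon (former O4) then opens the tethered epoxide at its secondary carbon. The closest known reaction types are the cinchona-ammonium phase-transfer enantioselective alkylative dearomatisation–annulation of 2-acyl-4,6-diprenylphloroglucinols and the enol-to-epoxide cyclisation of epoxidised prenyl groups in dearomatised acylphloroglucinols. The dihydrofuran closes 5-exo-tet, while 6-endo attack at the tertiary epoxide carbon is disfavoured under basic, non-ionising conditions. The quaternary (S) centre is set by the chiral ion pair that differentiates the two enantiotopic faces of the reacting ring carbon, and the carbinol (S) centre comes from the (S)-epoxide carbon of 9 by SN2 inversion, so any mismatch should appear as the separable cis diastereomer and not as the enantiomer. The step needs C- over O-alkylation (soft iodide, ion pair in toluene, O4 flanked by two prenyl groups) and closure through O4 rather than O2 (O2 is held in the caesium-chelated acyl β-diketone, which closure through O4 preserves).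

**Compound list**

1 | phloroglucinol (benzene-1,3,5-triol) | Oc1cc(O)cc(O)c1 | starting material
2 | isobutyryl chloride (2-methylpropanoyl chloride) | CC(C)C(Cl)=O | starting material
3 | 2-methyl-1-(2,4,6-trihydroxyphenyl)propan-1-one (phlorisobutyrophenone) | CC(C)C(=O)c1c(O)cc(O)cc1O | intermediate
4 | prenyl bromide (1-bromo-3-methylbut-2-ene) | CC(C)=CCBr | starting material
5 | deoxycohumulone, 2-methyl-1-[2,4,6-trihydroxy-3,5-bis(3-methylbut-2-en-1-yl)phenyl]propan-1-one | CC(C)C(=O)c1c(O)c(CC=C(C)C)c(O)c(CC=C(C)C)c1O | intermediate
6 | prenol (3-methylbut-2-en-1-ol) | CC(C)=CCO | starting material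
7 | (R)-(3,3-dimethyloxiran-2-yl)methanol ((R)-3,3-dimethylglycidol) | OC[C@H]1OC1(C)C | intermediate (not isolated)
8 | (R)-(3,3-dimethyloxiran-2-yl)methyl 4-methylbenzenesulfonate | Cc1ccc(cc1)S(=O)(=O)OC[C@H]1OC1(C)C | intermediate
9 | (S)-2-(iodomethyl)-3,3-dimethyloxirane | IC[C@H]1OC1(C)C | intermediate
10 | (6S)-6-{[(2R)-3,3-dimethyloxiran-2-yl]methyl}-3,5-dihydroxy-2-(2-methylpropanoyl)-4,6-bis(3-methylbut-2-en-1-yl)cyclohexa-2,4-dien-1-one (present as its caesium enolate) | CC(C)=CCC1=C(O)[C@](CC=C(C)C)(C[C@H]2OC2(C)C)C(=O)C(C(=O)C(C)C)=C1O | intermediate (not isolated)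
11 | (2S,3aS)-6-hydroxy-2-(2-hydroxypropan-2-yl)-3a,7-bis(3-methylbut-2-en-1-yl)-5-(2-methylpropanoyl)-3,3a-dihydro-1-benzofuran-4(2H)-one | CC(C)=CCC1=C2O[C@H](C(C)(C)O)C[C@]2(CC=C(C)C)C(=O)C(C(=O)C(C)C)=C1O | target

**Step count.** Total: 5 steps. Longest linear sequence: 3 steps (steps 1, 2, 5 or steps 3, 4, 5).

**Steps most likely to fail**

1. Step 5. O-alkylation of the phenolate may compete with C-alkylation, the ion pair may discriminate the two enantiotopic faces of the reacting ring carbon only weakly, and ring closure may stray to the oxygen next to the acyl carbon. Fallback (known biomimetic chemistry), setting out from 5: a third C-prenylation with 4 (NaOMe, MeOH, 0 °C) should give colupulone F1. Shi epoxidation of F1 (D-fructose-derived ketone, Oxone, K2CO3 buffer, MeCN–dimethoxymethane–water, 0 °C) is expected to oxidise one geminal prenyl group to the (R)-epoxide. This returns to the route at 10, together with the C6 epimer of 10 F2. Under the basic medium 10 should close to 11, while F2 should close to the (2S,3aR) cis diastereomer F3, to be removed by chromatography together with products of epoxidation at the third prenyl group.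

2. Step 2. Under- and over-prenylation and O-prenylation may erode the bis-C-prenylated product. Fallback, setting out from 3 and returning at 5: Lewis acid Friedel–Crafts prenylation with 2-methylbut-3-en-2-ol and BF3·OEt2 in dioxane at 23 °C, which works through a prenyl cation on the neutral phenol instead of phenolate alkylation; it makes no new compound (F0).

3. Step 3. Facial selectivity may be incomplete for this small trisubstituted allylic alcohol, and chloride may open the epoxide during the in situ tosylation. Fallback, setting out from 6 and returning at 9: the same asymmetric epoxidation is trapped in situ with 4-nitrobenzoyl chloride/Et3N to give crystalline (R)-(3,3-dimethyloxiran-2-yl)methyl 4-nitrobenzoate F4, which allows enrichment by recrystallisation. Methanolysis (K2CO3, MeOH, 0 °C) then releases 7, and Appel iodination (PPh3, I2, imidazole, CH2Cl2, 0 °C) should give 9 directly, bypassing 8.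

**Further compounds**

F1 | step 5 | colupulone, 3,5-dihydroxy-2-(2-methylpropanoyl)-4,6,6-tris(3-methylbut-2-en-1-yl)cyclohexa-2,4-dien-1-one | CC(C)=CCC1=C(O)C(CC=C(C)C)(CC=C(C)C)C(=O)C(C(=O)C(C)C)=C1O
F2 | step 5 | (6R)-6-{[(2R)-3,3-dimethyloxiran-2-yl]methyl}-3,5-dihydroxy-2-(2-methylpropanoyl)-4,6-bis(3-methylbut-2-en-1-yl)cyclohexa-2,4-dien-1-one (C6 epimer of 10) | CC(C)=CCC1=C(O)[C@@](CC=C(C)C)(C[C@H]2OC2(C)C)C(=O)C(C(=O)C(C)C)=C1O
F3 | step 5 | (2S,3aR)-6-hydroxy-2-(2-hydroxypropan-2-yl)-3a,7-bis(3-methylbut-2-en-1-yl)-5-(2-methylpropanoyl)-3,3a-dihydro-1-benzofuran-4(2H)-one (cis diastereomer of 11) | CC(C)=CCC1=C2O[C@H](C(C)(C)O)C[C@@]2(CC=C(C)C)C(=O)C(C(=O)C(C)C)=C1O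
F0 | step 2 | none | none
F4 | step 3 | (R)-(3,3-dimethyloxiran-2-yl)methyl 4-nitrobenzoate | O=C(OC[C@H]1OC1(C)C)c1ccc(cc1)[N+](=O)[O-]
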